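The synthesis rests on one disconnection in ring B. Across the trans ring fusion, C1 on C10 and C4 on C5 are trans vicinal substituents, the pattern that tandem conjugate addition and enolate alkylation of a cyclohexenone delivers by default. In one flask a vinyl cuprate forms C10–C1 and the resulting C5 enolate is alkylated by methyl bromoacetate (C5–C4). Both fusion centres are thereby fixed under relay from C8 and C9. The precursor 9 is the ring B 2-methylenone (carbonyl C6) with C8, quaternary C9 and silyl-protected C11 in place. Ring A is closed later by metathesis, and isofraxidin is attached last.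

Key step: step 7

Numbering: ring A is C1, C2, C3 (ketone), C4, C5, C10. Ring B is C5 to C10. C11 is the CH2O carbon on C9.
Assumption: the (R,R)-configured amine–thiourea of step 1 is taken to give (S)-3. If the sense of induction is the opposite, the equally available (S,S)-antipode is used and nothing else changes.

Step 1
Reactants: 1 (E)-hex-4-en-3-one; 2 dimethyl malonate
Product: 3 dimethyl 2-[(2S)-4-oxohexan-2-yl]propanedioate
Conditions: 2 (2 equiv), 1-[(1R,2R)-2-amino-1,2-diphenylethyl]-3-[3,5-bis(trifluoromethyl)phenyl]thiourea (10 mol %), PhCO2H (10 mol %), toluene, rt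
Reagents that add atoms: none
Why: Iminium-catalysed asymmetric Michael addition of a malonate to an acyclic enone, in which the primary amine condenses with the ketone, the thiourea binds the malonate, and attack on one face of the iminium ion sets C8 as S.

Step 2
Reactants: 3 dimethyl 2-[(2S)-4-oxohexan-2-yl]propanedioate
Product: 4 methyl (6S)-3,6-dimethyl-2,4-dioxocyclohexane-1-carboxylate (enolised; C1 and C3 labile)
Conditions: NaOMe (1.2 equiv), MeOH, 50 °C; then 1 M HCl
Reagents that add atoms: none
Why: Intramolecular Claisen (Dieckmann-type) condensation of the dimedone kind: the C5 enolate of the ethyl ketone is acylated by one malonate ester to close ring B, the stabilised enolate of the product drives the reaction, and non-acidic C8 is untouched.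

Step 3
Reactants: 4 methyl (6S)-3,6-dimethyl-2,4-dioxocyclohexane-1-carboxylate
Product: 5 methyl (6S)-4-methoxy-3,6-dimethyl-2-oxocyclohex-3-ene-1-carboxylate (C1 labile)
Conditions: HC(OMe)3, TsOH·H2O (cat.), MeOH, rt
Reagents that add atoms: trimethyl orthoformate, COC(OC)OC
Why: Acid-catalysed enol etherification of a cyclic 1,3-dione, which should occur at the less hindered C6 carbonyl next to C7H2, while the C10 carbonyl next to ester-bearing C9 remains as the vinylogous ester carbonyl.

Step 4
Reactants: 5 methyl (6S)-4-methoxy-3,6-dimethyl-2-oxocyclohex-3-ene-1-carboxylate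
Product: 6 methyl (1S,6S)-4-methoxy-1,3,6-trimethyl-2-oxocyclohex-3-ene-1-carboxylate (methyls on C1 and C6 trans)
Conditions: NaH, THF–DMF, 0 °C; MeI, 0 °C to rt
Reagents that add atoms: methyl iodide, CI
Why: C-alkylation of a β-keto ester enolate: A(1,2) strain with the coplanar C9 ester pushes the C8 methyl pseudoaxial, so MeI enters from the opposite face and quaternary C9 forms with its methyl trans to the C8 methyl and C11 cis to it.

Step 5
Reactants: 6 methyl (1S,6S)-4-methoxy-1,3,6-trimethyl-2-oxocyclohex-3-ene-1-carboxylate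
Product: 8 (4S,5S)-4-(hydroxymethyl)-2,4,5-trimethylcyclohex-2-en-1-one, via enol ether diol 7 (not isolated)
Conditions: LiAlH4, Et2O, 0 °C; then 2 M HCl, THF, rt
Reagents that add atoms: water, O
Why: Stork–Danheiser transposition combined with ester reduction: hydride converts the C11 ester into CH2OH and the C10 carbonyl into the allylic alcohol 7, and aqueous acid ionises C10–OH through the enol ether and hydrolyses it to the C6 enone without touching C8 or C9.

Step 6
Reactants: 8 (4S,5S)-4-(hydroxymethyl)-2,4,5-trimethylcyclohex-2-en-1-one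
Product: 9 (4S,5S)-4-({[tert-butyl(diphenyl)silyl]oxy}methyl)-2,4,5-trimethylcyclohex-2-en-1-one
Conditions: TBDPSCl, imidazole, DMAP (cat.), DMF, rt
Reagents that add atoms: tert-butyl(chloro)diphenylsilane, CC(C)(C)[Si](Cl)(c1ccccc1)c1ccccc1
Why: Standard imidazole-promoted silylation of a primary alcohol, chosen because the bulky, non-coordinating silyl ether should survive every later base, organometallic and palladium step.

Step 7
Reactants: 9 (4S,5S)-4-({[tert-butyl(diphenyl)silyl]oxy}methyl)-2,4,5-trimethylcyclohex-2-en-1-one; 10 vinylmagnesium bromide; 11 methyl bromoacetate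
Product: 13 methyl 2-[(1S,2R,3S,4S)-3-({[tert-butyl(diphenyl)silyl]oxy}methyl)-2-ethenyl-1,3,4-trimethyl-6-oxocyclohexyl]acetate, via bromomagnesium enolate 12 (not isolated)
Conditions: (CH2=CH)2CuMgBr from 10 (2.4 equiv) and CuBr·SMe2 (1.2 equiv), THF–Me2S, −78 °C; 9, −78 to −30 °C; then DMPU, 11 (4 equiv), −30 °C to rt; aq NH4Cl
Reagents that add atoms: vinylmagnesium bromide, C=C[Mg]Br; methyl bromoacetate, BrCC(=O)OC
Why: The divinylcuprate adds 1,4 to the enone (π-complex, trivalent copper intermediate at C10, reductive elimination) and leaves the regiodefined C5=C6 enolate 12, which DMPU activates for SN2 attack on the reactive α-bromo ester; this is the known tandem vicinal dialkylation of cyclohexenones, and no ring is closed. C10: in the lower-energy half-chair of 9 the C8 methyl sits equatorial, which forces its cis neighbour C11H2OSi into the axial position on C9, so the stereoelectronically preferred axial attack comes from the other face, trans to both the C8 methyl (the usual 3,5-trans rule) and C11. C5: A(1,2) strain against the C5 methyl holds the new vinyl group pseudoaxial in 12, and because C9 is quaternary an axially approaching electrophile meets one syn-axial C9 substituent whichever half-chair reacts, so the vicinal vinyl group decides and the bromoacetate enters anti to it, placing C4 trans to C1. The step needs 1,4 over 1,2 addition (soft cuprate, non-chelating silyl ether), C over O alkylation (soft primary bromide) and the two facial choices above, all relayed from C8 and C9. Alkylation can occur only at C5 because 12 is generated regiospecifically and is trapped before proton transfer can move the enolate to C7.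

Step 8
Reactants: 13 methyl 2-[(1S,2R,3S,4S)-3-({[tert-butyl(diphenyl)silyl]oxy}methyl)-2-ethenyl-1,3,4-trimethyl-6-oxocyclohexyl]acetate
Product: 14 methyl 2-[(1S,4S,5S,6R)-5-({[tert-butyl(diphenyl)silyl]oxy}methyl)-6-ethenyl-1,4,5-trimethyl-2-(trifluoromethylsulfonyloxy)cyclohex-2-en-1-yl]acetate (C6–C7 enol triflate)
Conditions: KN(SiMe3)2, THF, −78 °C; N-(5-chloropyridin-2-yl)bis(trifluoromethanesulfonimide), −78 to −20 °C
Reagents that add atoms: N-(5-chloropyridin-2-yl)bis(trifluoromethanesulfonimide), Clc1ccc(nc1)N(S(=O)(=O)C(F)(F)F)S(=O)(=O)C(F)(F)F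
Why: Enol triflate formation: kinetic enolisation can go only toward C7, the sole hydrogen-bearing α position of the C6 ketone and more acidic than the ester CH2, and the enolate oxygen is sulfonylated at low temperature before it can attack the ester.

Step 9
Reactants: 14 C6–C7 enol triflate
Product: 15 methyl 2-[(1R,4S,5S,6S)-5-({[tert-butyl(diphenyl)silyl]oxy}methyl)-6-ethenyl-1,4,5-trimethylcyclohex-2-en-1-yl]acetate
Conditions: Pd(OAc)2 (5 mol %), PPh3 (10 mol %), HCO2H, Et3N, DMF, 60 °C
Reagents that add atoms: none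
Why: Palladium-catalysed formate reduction of an enol triflate: oxidative addition to zerovalent palladium, formate exchange, loss of CO2 and reductive elimination replace OTf by H, which removes the C6 oxygen and spares the vinyl group and the ester.

Step 10
Reactants: 15 methyl 2-[(1R,4S,5S,6S)-5-({[tert-butyl(diphenyl)silyl]oxy}methyl)-6-ethenyl-1,4,5-trimethylcyclohex-2-en-1-yl]acetate
Product: 16 2-[(1R,4S,5S,6S)-5-({[tert-butyl(diphenyl)silyl]oxy}methyl)-6-ethenyl-1,4,5-trimethylcyclohex-2-en-1-yl]-N-methoxy-N-methylacetamide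
Conditions: MeNH(OMe)·HCl, iPrMgCl, THF, −20 to 0 °C
Reagents that add atoms: N,O-dimethylhydroxylamine hydrochloride, CNOC.Cl
Why: Weinreb amidation of an ester by the chloromagnesium amide made in situ, carried out while C4 is still an unbranched CH2 so that the acyl carbon C3 stays accessible.

Step 11
Reactants: 16 Weinreb amide; 10 vinylmagnesium bromide
Product: 17 1-[(1R,4S,5S,6S)-5-({[tert-butyl(diphenyl)silyl]oxy}methyl)-6-ethenyl-1,4,5-trimethylcyclohex-2-en-1-yl]but-3-en-2-one
Conditions: 10, THF, 0 °C; inverse quench into cold 1 M HCl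
Reagents that add atoms: vinylmagnesium bromide, C=C[Mg]Br
Why: Weinreb ketone synthesis: the chelated tetrahedral adduct stops at single addition, and the acidic inverse quench protonates the released amine before it can add to the new vinyl ketone.

Step 12
Reactants: 17 1-[(1R,4S,5S,6S)-5-({[tert-butyl(diphenyl)silyl]oxy}methyl)-6-ethenyl-1,4,5-trimethylcyclohex-2-en-1-yl]but-3-en-2-one
Product: 18 (4aS,5S,6S,8aR)-5-({[tert-butyl(diphenyl)silyl]oxy}methyl)-5,6,8a-trimethyl-4a,5,6,8a-tetrahydronaphthalen-2(1H)-one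
Conditions: second-generation Hoveyda–Grubbs catalyst, (H2IMes)Cl2Ru=CH(2-iPrOC6H4) (5–10 mol %), toluene (high dilution), 80 °C, argon sparge
Reagents that add atoms: none
Why: Ring-closing metathesis joins C1 and C2 with loss of ethene to form the six-membered ring A enone; the trans relation of C1 and C4 set in step 7 becomes the trans ring fusion, and the unstrained C6=C7 cyclohexene remains a spectator.

Step 13
Reactants: 18 (4aS,5S,6S,8aR)-5-({[tert-butyl(diphenyl)silyl]oxy}methyl)-5,6,8a-trimethyl-4a,5,6,8a-tetrahydronaphthalen-2(1H)-one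
Product: 19 (4aS,5S,6S,8aR)-5-({[tert-butyl(diphenyl)silyl]oxy}methyl)-1,5,6,8a-tetramethyl-4a,5,6,8a-tetrahydronaphthalen-2(1H)-one (C4 methyl, configuration open)
Conditions: LiN(iPr)2, THF, −78 °C; MeI, −78 to −20 °C
Reagents that add atoms: methyl iodide, CI
Why: Kinetic α′-deprotonation of the enone gives the cross-conjugated C3–C4 dienolate (C4 is the only α′ site), which is methylated by MeI; the C4 configuration is left open here because step 14 corrects it.

Step 14
Reactants: 19 C4-methylated dienone
Product: 21 (1S,4aS,5S,6S,8aR)-5-({[tert-butyl(diphenyl)silyl]oxy}methyl)-1,5,6,8a-tetramethyloctahydronaphthalen-2(1H)-one, via C4-epimeric ketone mixture 20 (not isolated)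
Conditions: H2 (1–4 atm), 10% Pd/C, EtOAc, rt; filter; NaOMe (0.3 equiv), MeOH, 40 °C
Reagents that add atoms: none
Why: Heterogeneous hydrogenation saturates C1=C2 and C6=C7 (only CH2 groups result), and base-mediated enolisation then equilibrates C4, now the only epimerisable stereocentre, to the more stable equatorial methyl (4S), anti to C10 and free of 1,3-diaxial contacts.

Step 15
Reactants: 21 (1S,4aS,5S,6S,8aR)-5-({[tert-butyl(diphenyl)silyl]oxy}methyl)-1,5,6,8a-tetramethyloctahydronaphthalen-2(1H)-one
Product: 22 (1S,4aS,5S,6S,8aR)-5-(hydroxymethyl)-1,5,6,8a-tetramethyloctahydronaphthalen-2(1H)-one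
Conditions: Bu4NF, THF, 50 °C
Reagents that add atoms: none
Why: Fluoride-mediated silyl ether cleavage driven by Si–F bond formation; the mildly basic medium cannot disturb C4, which already holds its equilibrium configuration.

Step 16
Reactants: 22 (1S,4aS,5S,6S,8aR)-5-(hydroxymethyl)-1,5,6,8a-tetramethyloctahydronaphthalen-2(1H)-one; 23 isofraxidin (7-hydroxy-6,8-dimethoxycoumarin)
Product: 24 7-{[(1S,2S,4aR,5S,8aS)-1,2,4a,5-tetramethyl-6-oxodecahydronaphthalen-1-yl]methoxy}-6,8-dimethoxy-2H-chromen-2-one (CNP0225022.2)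
Conditions: PPh3, DIAD, toluene (about 1 M), 0 to 70 °C
Reagents that add atoms: none
Why: Mitsunobu etherification: the acidic 7-OH of 23 protonates the PPh3–DIAD betaine, C11–OH is activated as its oxyphosphonium salt, and the phenoxide displaces it by SN2 at the primary carbon so that no stereocentre is touched, with high concentration and heat compensating for the neopentyl setting.

Compound list
1 | (E)-hex-4-en-3-one | C/C=C/C(=O)CC | starting material
2 | dimethyl malonate | COC(=O)CC(=O)OC | starting material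
3 | dimethyl 2-[(2S)-4-oxohexan-2-yl]propanedioate | CCC(=O)C[C@H](C)C(C(=O)OC)C(=O)OC | intermediate
4 | methyl (6S)-3,6-dimethyl-2,4-dioxocyclohexane-1-carboxylate | COC(=O)C1[C@@H](C)CC(=O)C(C)C1=O | intermediate
5 | methyl (6S)-4-methoxy-3,6-dimethyl-2-oxocyclohex-3-ene-1-carboxylate | COC(=O)C1[C@@H](C)CC(OC)=C(C)C1=O | intermediate
6 | methyl (1S,6S)-4-methoxy-1,3,6-trimethyl-2-oxocyclohex-3-ene-1-carboxylate | COC(=O)[C@@]1(C)[C@@H](C)CC(OC)=C(C)C1=O | intermediate
7 | (5S,6R)-6-(hydroxymethyl)-3-methoxy-2,5,6-trimethylcyclohex-2-en-1-ol (carbinol epimers) | OC[C@]1(C)C(O)C(C)=C(OC)C[C@@H]1C | intermediate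
8 | (4S,5S)-4-(hydroxymethyl)-2,4,5-trimethylcyclohex-2-en-1-one | OC[C@]1(C)C=C(C)C(=O)C[C@@H]1C | intermediate
9 | (4S,5S)-4-({[tert-butyl(diphenyl)silyl]oxy}methyl)-2,4,5-trimethylcyclohex-2-en-1-one | CC(C)(C)[Si](c1ccccc1)(c1ccccc1)OC[C@]1(C)C=C(C)C(=O)C[C@@H]1C | intermediate
10 | vinylmagnesium bromide | C=C[Mg]Br | starting material
11 | methyl bromoacetate | BrCC(=O)OC | starting material
12 | bromomagnesium C5=C6 enolate carrying the C10 vinyl group | CC(C)(C)[Si](c1ccccc1)(c1ccccc1)OC[C@]1(C)[C@@H](C=C)C(C)=C(O[Mg]Br)C[C@@H]1C | intermediate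
13 | methyl 2-[(1S,2R,3S,4S)-3-({[tert-butyl(diphenyl)silyl]oxy}methyl)-2-ethenyl-1,3,4-trimethyl-6-oxocyclohexyl]acetate | CC(C)(C)[Si](c1ccccc1)(c1ccccc1)OC[C@]1(C)[C@@H](C=C)[C@](C)(CC(=O)OC)C(=O)C[C@@H]1C | intermediate
14 | C6–C7 enol triflate of 13, (1S,4S,5S,6R) | CC(C)(C)[Si](c1ccccc1)(c1ccccc1)OC[C@]1(C)[C@@H](C=C)[C@](C)(CC(=O)OC)C(OS(=O)(=O)C(F)(F)F)=C[C@@H]1C | intermediate
15 | methyl 2-[(1R,4S,5S,6S)-5-({[tert-butyl(diphenyl)silyl]oxy}methyl)-6-ethenyl-1,4,5-trimethylcyclohex-2-en-1-yl]acetate | CC(C)(C)[Si](c1ccccc1)(c1ccccc1)OC[C@]1(C)[C@@H](C=C)[C@](C)(CC(=O)OC)C=C[C@@H]1C | intermediate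
16 | N-methoxy-N-methylamide of 15, (1R,4S,5S,6S) | CC(C)(C)[Si](c1ccccc1)(c1ccccc1)OC[C@]1(C)[C@@H](C=C)[C@](C)(CC(=O)N(C)OC)C=C[C@@H]1C | intermediate
17 | vinyl ketone, 1-[(1R,4S,5S,6S)-…cyclohex-2-en-1-yl]but-3-en-2-one | CC(C)(C)[Si](c1ccccc1)(c1ccccc1)OC[C@]1(C)[C@@H](C=C)[C@](C)(CC(=O)C=C)C=C[C@@H]1C | intermediate
18 | (4aS,5S,6S,8aR)-5-({[tert-butyl(diphenyl)silyl]oxy}methyl)-5,6,8a-trimethyl-4a,5,6,8a-tetrahydronaphthalen-2(1H)-one | CC(C)(C)[Si](c1ccccc1)(c1ccccc1)OC[C@]1(C)[C@H]2C=CC(=O)C[C@]2(C)C=C[C@@H]1C | intermediate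
19 | 1-methyl derivative of 18 (C4 configuration open) | CC(C)(C)[Si](c1ccccc1)(c1ccccc1)OC[C@]1(C)[C@H]2C=CC(=O)C(C)[C@]2(C)C=C[C@@H]1C | intermediate
20 | saturated C3 ketone, C4 epimers | CC(C)(C)[Si](c1ccccc1)(c1ccccc1)OC[C@]1(C)[C@H]2CCC(=O)C(C)[C@]2(C)CC[C@@H]1C | intermediate
21 | (1S,4aS,5S,6S,8aR)-5-({[tert-butyl(diphenyl)silyl]oxy}methyl)-1,5,6,8a-tetramethyloctahydronaphthalen-2(1H)-one | CC(C)(C)[Si](c1ccccc1)(c1ccccc1)OC[C@]1(C)[C@H]2CCC(=O)[C@@H](C)[C@]2(C)CC[C@@H]1C | intermediate
22 | (1S,4aS,5S,6S,8aR)-5-(hydroxymethyl)-1,5,6,8a-tetramethyloctahydronaphthalen-2(1H)-one | OC[C@]1(C)[C@H]2CCC(=O)[C@@H](C)[C@]2(C)CC[C@@H]1C | intermediate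
23 | isofraxidin | COc1cc2ccc(=O)oc2c(OC)c1O | starting material
24 | 7-{[(1S,2S,4aR,5S,8aS)-1,2,4a,5-tetramethyl-6-oxodecahydronaphthalen-1-yl]methoxy}-6,8-dimethoxy-2H-chromen-2-one | COc1cc2ccc(=O)oc2c(OC)c1OC[C@]1(C)[C@H]2CCC(=O)[C@@H](C)[C@]2(C)CC[C@@H]1C | target

Total step count: 16. Longest linear sequence: 16 steps (1 and 2 to 24).

Steps most likely to fail

**Step 7.**
- Risk: 1,4-addition may be slow at C10, which lies next to quaternary C9. Proton transfer may then intervene, or C-alkylation of the crowded magnesium enolate may be sluggish and poorly face-selective.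
- Fallback (from 9, back at 13): the two bond formations are separated.
  - The same cuprate is added in the presence of Me3SiCl (chlorosilane-accelerated conjugate addition), and the regiodefined trimethylsilyl enol ether F1 is isolated.
  - MeLi in THF then cleaves the O–Si bond to the salt-free lithium enolate F2.
  - F2 is alkylated with 11 in THF–DMPU to give 13.

**Step 12.**
- Risk: metathesis may stall. The C10 vinyl group lies between two quaternary carbons, and ring B must flip to bring C1 and C4 gauche. The catalyst may also be diverted to intermolecular coupling or to C6=C7.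
- Fallback (from 16, back at 21): ring A is closed at C2–C3 by anionic acylation, which keeps both vinyl carbons.
  - LiN(iPr)2 and MeI convert 16 into the α-methyl Weinreb amide F3.
  - 9-BBN followed by NaBO3·4H2O hydroborates only the terminal vinyl group, giving the primary alcohol F4.
  - I2, PPh3 and imidazole give the primary iodide F5.
  - Iodine–lithium exchange with t-BuLi (Et2O–pentane, −78 °C) triggers attack of C2 on the amide, giving the Δ6 ring A ketone F6.
  - The conditions of step 14 turn F6 into 21.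

**Step 16.**
- Risk: the oxyphosphonium salt at neopentyl C11 may resist displacement by the di-ortho-substituted, weakly nucleophilic phenoxide. The activated alcohol would then be lost to side reactions.
- Fallback (from 22, back at 24): the redox condensation is replaced by a sulfonate displacement.
  - Tf2O and 2,6-lutidine (CH2Cl2, −78 °C) give the neopentyl triflate F7.
  - The preformed cesium phenoxide F8 of 23 (Cs2CO3, DMF) displaces triflate at rt to 50 °C to give 24.

Further compounds
F1 | step 7 | trimethylsilyl enol ether (C5=C6) carrying the C10 vinyl group | CC(C)(C)[Si](c1ccccc1)(c1ccccc1)OC[C@]1(C)[C@@H](C=C)C(C)=C(O[Si](C)(C)C)C[C@@H]1C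
F2 | step 7 | lithium enolate (C5=C6) | CC(C)(C)[Si](c1ccccc1)(c1ccccc1)OC[C@]1(C)[C@@H](C=C)C(C)=C(O[Li])C[C@@H]1C
F3 | step 12 | α-methyl Weinreb amide (C4 epimers) | CC(C)(C)[Si](c1ccccc1)(c1ccccc1)OC[C@]1(C)[C@@H](C=C)[C@](C)(C(C)C(=O)N(C)OC)C=C[C@@H]1C
F4 | step 12 | primary alcohol at C2 | CC(C)(C)[Si](c1ccccc1)(c1ccccc1)OC[C@]1(C)[C@@H](CCO)[C@](C)(C(C)C(=O)N(C)OC)C=C[C@@H]1C
F5 | step 12 | primary iodide at C2 | CC(C)(C)[Si](c1ccccc1)(c1ccccc1)OC[C@]1(C)[C@@H](CCI)[C@](C)(C(C)C(=O)N(C)OC)C=C[C@@H]1C
F6 | step 12 | Δ6 ring A ketone (C4 epimers) | CC(C)(C)[Si](c1ccccc1)(c1ccccc1)OC[C@]1(C)[C@H]2CCC(=O)C(C)[C@]2(C)C=C[C@@H]1C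
F7 | step 16 | C11 triflate of 22 | O=S(=O)(OC[C@]1(C)[C@H]2CCC(=O)[C@@H](C)[C@]2(C)CC[C@@H]1C)C(F)(F)F
F8 | step 16 | cesium 6,8-dimethoxy-2-oxochromen-7-olate | COc1cc2ccc(=O)oc2c(OC)c1[O-].[Cs+]
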